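One millimole per litre of second reagent can serve one millimole per litre of starting material, provided each target takes up one second reagent. That is my assumption; no reading follows the second reagent.

| flask | starting material | partner | second reagent | remark | time |
|---|---|---|---|---|---|
| elm | 15 mM | 32 mM | 24 mM | run made earlier |  |
| Monday's | 15 mM | 48.0 mM | 24.0 mM |  | 12 h |
| Sunday's | 30 mM | 48.0 mM | 24.0 mM |  | 12 h |
| Thursday's | 60 mM | 48.0 mM | 24.0 mM |  | 12 h |
| Saturday's | 120 mM | 48.0 mM | 24.0 mM |  | 12 h |
| Tuesday's | 250 mM | 48.0 mM | 24.0 mM |  | 12 h |

elm run (percent of the starting material charged)

| time / h | target / % | starting material / % |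
|---|---|---|
| 0.333 | 2 | 29 |
| 0.833 | 6 | 4 |
| 2.00 | 13 | 3 |
| 4.00 | 20 | 0 |

(standard deviation of a reading: 1.5 percentage points)

- "hardly changes" means that all values lie within two and a half points (for a concentration: within two and a half percent of the largest)

1. [target] at the end for Monday's, Sunday's, Thursday's, Saturday's, Tuesday's, in this order
2. how that number moves from the first to the last of them (falls, then rises / rises all the way / falls all the way / rises, then falls / hardly changes)

In Monday's flask, c(second reagent) = 24.0 mM and c(starting material) = 15 mM give 160%. This figure, the charge of second reagent as a share of the charge of starting material, is the reagent ceiling. It bounds the target together with anything else that takes up second reagent.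

The elm run is the neighbour of Monday's flask: its ceiling is the same, 160%, and it differs in the partner, 32 mM against 48.0 mM. In the elm run, the readings at 0.833 h show 4% starting material and 6% target, so 90.0% of the charge stands in forms nobody measured. The target then reads 13% at 2.00 h and 20% at 4.00 h, below the ceiling. The ceiling lies above the whole charge, so by this count starting material, not second reagent, is the limiting reagent in both flasks.

By my reckoning the picture changes further along the row. The ceiling falls to 40.0% in Thursday's flask and 9.60% in Tuesday's, because less second reagent is charged than starting material. The readings do not show whether the unmeasured forms have already taken up second reagent.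

The forecast gave 7 mM, 12 mM, 16.6 mM, 16.8 mM and 17 mM, a row that rises all the way, in its words “I expect a rise that flattens”. Its highest value stays under 24.0 mM.

The flasks give 4.57 mM, 6.07 mM, 1.42 mM, 0.485 mM and 0.202 mM, a row that rises, then falls.

    second reagent + intermediate → target (k = 35.0 M⁻¹ h⁻¹)
    starting material + second reagent → side product (k = 160 M⁻¹ h⁻¹)
    starting material + partner → intermediate (k = 35.0 M⁻¹ h⁻¹)
    intermediate → decomposed reagent (k = 0.0620 h⁻¹)

In Thursday's flask, second reagent stands at 0% of its charge after 6.00 h, with target at 2.37% and side product at 37.6% of the starting material charged. Monday's ceiling of 160% stays clear of its target and side product together, 95.4% after 12.0 h. Thursday's ceiling, 40.0%, meets the same sum after 12.0 h, 40.0%.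

The data are calculated for substances that don't exist; noise was put on by code.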